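**Retrosynthetic overview**
- Structural feature: the oxygens on C2 (ring A) and C2' (ring B) flank the C1–C1' bond, so one silicon atom can bridge them. The C2'(O)–C3'(OMe)–C4'(H)–C5'(CH2CH2CO2R) edge of ring B is the C3–C6 diene of a 3-oxy-4-methoxy-6-alkyl-2-pyrone. C1' and C6' are the two carbons of an ethynyl group on C1 of ring A.
- Target ⇒ (ester hydrolysis, Si–O cleavage) dibenzo-dioxasilepine diester ⇒ (pyrone–alkyne [4+2] with CO2 loss, forming C1'–C2' and C5'–C6') an ethynylphenol and a hydroxypyrone joined through O–Si(iPr)2–O.
- The tethered precursor comes from iPr2SiCl2, a 2-ethynylphenol and a 3-hydroxypyrone. The ethynylphenol is made from methyl dihydroferulate by ortho-iodination, Sonogashira coupling and desilylation. The hydroxypyrone is made from 4-hydroxy-6-methyl-2-pyrone by O-methylation, alkylation at the C6 methyl group, C3 bromination and borylation–oxidation.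
- Ring order: ring A and the pyrone ring are purchased. Ring B and the seven-membered O–Si–O ring form together in the key step, and the seven-membered ring is then opened.

Key step: step 9

Remark: the target has no stereocentre, and its biaryl axis (ortho substituents OH and H on each ring) is not configurationally stable. The SMILES without stereodescriptors is therefore complete. Intermediate 17 is racemic and transient.

**Step 1**
Reactants: 1 4-hydroxy-6-methyl-2-pyrone
Product: 2 4-methoxy-6-methyl-2-pyrone
Conditions: Me2SO4, K2CO3, acetone, reflux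
Reagents that add atoms: dimethyl sulfate, COS(=O)(=O)OC
Why: Williamson-type O-alkylation of the acidic vinylogous acid OH at C4, which under K2CO3/acetone should give the 4-methoxy-2-pyrone rather than the 2-methoxy-4-pyrone isomer.

**Step 2**
Reactants: 2 4-methoxy-6-methyl-2-pyrone; 3 methyl bromoacetate
Product: 5 methyl 3-(4-methoxy-2-oxo-2H-pyran-6-yl)propanoate, via lithium dienolate 4 (not isolated)
Conditions: LiHMDS (1.0 equiv), THF, −78 °C; then 3, DMPU, −78 → −30 °C
Reagents that add atoms: none
Why: Vinylogous enolate alkylation, in which the amide base deprotonates the C6 methyl group and the soft extended enolate 4 should displace bromide from the α-bromo ester by SN2 at its exocyclic carbon, restoring the pyrone.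

**Step 3**
Reactants: 5 methyl 3-(4-methoxy-2-oxo-2H-pyran-6-yl)propanoate
Product: 6 methyl 3-(3-bromo-4-methoxy-2-oxo-2H-pyran-6-yl)propanoate
Conditions: NBS, MeCN, rt, dark
Reagents that add atoms: N-bromosuccinimide, O=C1CCC(=O)N1Br
Why: Electrophilic bromination at C3, the nucleophilic β-carbon of the 4-methoxy enol ether and the usual halogenation site of 4-methoxy-6-alkyl-2-pyrones, under ionic conditions in the dark that avoid side-chain bromination.

**Step 4**
Reactants: 6 methyl 3-(3-bromo-4-methoxy-2-oxo-2H-pyran-6-yl)propanoate
Product: 8 methyl 3-(3-hydroxy-4-methoxy-2-oxo-2H-pyran-6-yl)propanoate, via pinacol boronate 7 (not isolated)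
Conditions: B2pin2, Pd(dppf)Cl2 (5 mol %), KOAc, 1,4-dioxane, 85 °C; filter, concentrate; then 30% H2O2, phosphate buffer pH 7, THF, 0 °C → rt; work-up at pH 3
Reagents that add atoms: hydrogen peroxide (oxygen on C3), OO; bis(pinacolato)diboron (boron of 7 only), CC1(C)OB(OC1(C)C)B1OC(C)(C)C(C)(C)O1
Why: Miyaura borylation of the C3–Br bond followed by boronate oxidation (peroxide addition and 1,2-shift from B to O) should exchange Br for OH, and KOAc and buffered H2O2 are mild enough for the lactone and the methyl ester.

**Step 5**
Reactants: 9 methyl 3-(4-hydroxy-3-methoxyphenyl)propanoate (methyl dihydroferulate)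
Product: 10 methyl 3-(4-hydroxy-3-iodo-5-methoxyphenyl)propanoate
Conditions: NIS, p-TsOH·H2O (10 mol %), MeCN, 0 °C → rt
Reagents that add atoms: N-iodosuccinimide, O=C1CCC(=O)N1I
Why: Electrophilic aromatic iodination directed by the free phenol, the strongest donor, whose para position and one ortho position are blocked, so the remaining ortho carbon should react.

**Step 6**
Reactants: 10 methyl 3-(4-hydroxy-3-iodo-5-methoxyphenyl)propanoate; 11 trimethylsilylacetylene
Product: 12 methyl 3-[4-hydroxy-3-methoxy-5-(trimethylsilylethynyl)phenyl]propanoate
Conditions: PdCl2(PPh3)2 (3 mol %), CuI (5 mol %), Et3N, THF, rt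
Reagents that add atoms: none
Why: Sonogashira coupling (oxidative addition of the aryl iodide to zerovalent palladium, then transfer of the copper acetylide), in which room temperature and the bulky silyl group should hold back cyclisation of the free ortho phenol to a benzofuran.

**Step 7**
Reactants: 12 methyl 3-[4-hydroxy-3-methoxy-5-(trimethylsilylethynyl)phenyl]propanoate
Product: 13 methyl 3-(3-ethynyl-4-hydroxy-5-methoxyphenyl)propanoate
Conditions: K2CO3 (0.3 equiv), MeOH, 0 °C → rt
Reagents that add atoms: none
Why: Base-catalysed methanolysis of the alkynyl C–Si bond (protodesilylation), in which ester exchange with MeOH is degenerate and the low temperature avoids base-induced benzofuran formation.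

**Step 8**
Reactants: 13 methyl 3-(3-ethynyl-4-hydroxy-5-methoxyphenyl)propanoate; 14 dichlorodiisopropylsilane; 8 methyl 3-(3-hydroxy-4-methoxy-2-oxo-2H-pyran-6-yl)propanoate
Product: 16 mixed diisopropylsilylene bis-ether (phenol oxygen of 13 joined through Si(iPr)2 to the C3 oxygen of 8), via aryloxychlorosilane 15 (not isolated)
Conditions: 13 added slowly to 14 (1.1 equiv), Et3N, CH2Cl2, 0 °C; then 8, Et3N, DMAP (cat.), rt; Et3N-deactivated SiO2 plug
Reagents that add atoms: none
Why: Stepwise nucleophilic substitution at silicon (unsymmetrical silaketal formation), in which the two isopropyl groups and the doubly ortho-substituted phenol make the second chloride much slower to leave than the first, so 15 should persist until the more acidic hydroxypyrone and DMAP are added.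

**Step 9**
Reactants: 16 mixed diisopropylsilylene bis-ether
Product: 18 dimethyl 3,3'-(6,6-diisopropyl-4,8-dimethoxydibenzo[d,f][1,3,2]dioxasilepine-2,10-diyl)dipropanoate, via bicyclic lactone 17 (not isolated)
Conditions: o-dichlorobenzene (0.01 M), BHT (cat.), 180 °C, sealed tube, Ar
Reagents that add atoms: none
Why: Proposed new method: the ethynyl group of ring A should add across C3 and C6 of the tethered 2-pyrone in a thermal intramolecular [4+2] cycloaddition (new bonds C1'–C2' and C5'–C6'), and the 2-oxabicyclo[2.2.2]octadienone 17 should then lose CO2 by retro-[4+2] at the same temperature, which makes the sequence irreversible. The closest known reaction types are the intramolecular Diels–Alder/decarboxylation of 2-pyrones bearing tethered alkynes and the temporary silicon-tethered Diels–Alder reaction; a tether running through the 3-oxygen of a 2-pyrone has not been shown. Ring B closes by cycloaddition (four carbons from the pyrone, two from the alkyne), and the seven-membered dioxasilepine closes in the same event because C1'–C2' is also its last bond. The two bridgehead stereocentres of 17 disappear with CO2, so 18 has none. The selectivity needed is regiochemical (pyrone C3 to the internal alkyne carbon) and intra- over intermolecular: the five-atom C–C–O–Si–O link can only span C3 and the internal carbon, two of its atoms are fixed ortho on ring A, the isopropyl groups favour the folded conformer (Thorpe–Ingold effect), and high dilution suppresses dimerisation. In 17 the bridgehead C–O bond and the vinylic C–aryl bond are nearly eclipsed, as in a 2,2'-biphenol silylene, so the tether should add little strain to the transition state.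

**Step 10**
Reactants: 18 dioxasilepine diester
Product: 19 dimethyl 3,3'-(6,6'-dihydroxy-5,5'-dimethoxy[1,1'-biphenyl]-3,3'-diyl)dipropanoate
Conditions: HF·pyridine, pyridine, THF, 0 °C → rt (plastic vessel)
Reagents that add atoms: none
Why: Fluoride-driven cleavage of both aryl Si–O bonds (desilylation), paid for by the strong Si–F bonds, under buffered conditions that leave methyl esters and aryl methyl ethers untouched.

**Step 11**
Reactants: 19 biphenol dimethyl ester
Product: 20 3,3'-(6,6'-dihydroxy-5,5'-dimethoxy[1,1'-biphenyl]-3,3'-diyl)dipropanoic acid (target)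
Conditions: LiOH·H2O (6 equiv), THF/MeOH/H2O, rt, Ar (degassed); then 1 M HCl
Reagents that add atoms: lithium hydroxide (oxygen of each new CO2H), [Li+].[OH-]
Why: Saponification of two unhindered methyl esters by acyl–oxygen cleavage, with air excluded to protect the electron-rich biphenolate and acidification releasing the diacid.

**Compound list**
1 | 4-hydroxy-6-methyl-2-pyrone | CC1=CC(O)=CC(=O)O1 | starting material
2 | 4-methoxy-6-methyl-2-pyrone | CC1=CC(OC)=CC(=O)O1 | intermediate
3 | methyl bromoacetate | COC(=O)CBr | starting material
4 | lithium dienolate of 2 (2-lithiooxy-4-methoxy-6-methylene-6H-pyran) | C=C1C=C(OC)C=C(O[Li])O1 | intermediate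
5 | methyl 3-(4-methoxy-2-oxo-2H-pyran-6-yl)propanoate | COC(=O)CCC1=CC(OC)=CC(=O)O1 | intermediate
6 | methyl 3-(3-bromo-4-methoxy-2-oxo-2H-pyran-6-yl)propanoate | COC(=O)CCC1=CC(OC)=C(Br)C(=O)O1 | intermediate
7 | methyl 3-[4-methoxy-2-oxo-3-(pinacolatoboryl)-2H-pyran-6-yl]propanoate | COC(=O)CCC1=CC(OC)=C(B2OC(C)(C)C(C)(C)O2)C(=O)O1 | intermediate
8 | methyl 3-(3-hydroxy-4-methoxy-2-oxo-2H-pyran-6-yl)propanoate | COC(=O)CCC1=CC(OC)=C(O)C(=O)O1 | intermediate
9 | methyl 3-(4-hydroxy-3-methoxyphenyl)propanoate | COC(=O)CCc1ccc(O)c(OC)c1 | starting material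
10 | methyl 3-(4-hydroxy-3-iodo-5-methoxyphenyl)propanoate | COC(=O)CCc1cc(I)c(O)c(OC)c1 | intermediate
11 | trimethylsilylacetylene | C#C[Si](C)(C)C | starting material
12 | methyl 3-[4-hydroxy-3-methoxy-5-(trimethylsilylethynyl)phenyl]propanoate | COC(=O)CCc1cc(OC)c(O)c(C#C[Si](C)(C)C)c1 | intermediate
13 | methyl 3-(3-ethynyl-4-hydroxy-5-methoxyphenyl)propanoate | COC(=O)CCc1cc(OC)c(O)c(C#C)c1 | intermediate
14 | dichlorodiisopropylsilane | CC(C)[Si](Cl)(Cl)C(C)C | starting material
15 | methyl 3-{4-[chloro(diisopropyl)silyloxy]-3-ethynyl-5-methoxyphenyl}propanoate | COC(=O)CCc1cc(OC)c(O[Si](Cl)(C(C)C)C(C)C)c(C#C)c1 | intermediate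
16 | mixed diisopropylsilylene bis-ether of 13 (phenol O) and 8 (pyrone 3-O) | COC(=O)CCc1cc(OC)c(O[Si](C(C)C)(C(C)C)OC2=C(OC)C=C(CCC(=O)OC)OC2=O)c(C#C)c1 | intermediate
17 | 2-oxabicyclo[2.2.2]octa-5,7-dien-3-one cycloadduct fused to the seven-membered O–Si–O ring (racemic, transient) | COC(=O)CCc1cc(OC)c2O[Si](C(C)C)(C(C)C)OC34C(=O)OC(CCC(=O)OC)(C=C3OC)C=C4c2c1 | intermediate
18 | dimethyl 3,3'-(6,6-diisopropyl-4,8-dimethoxydibenzo[d,f][1,3,2]dioxasilepine-2,10-diyl)dipropanoate | COC(=O)CCc1cc(OC)c2O[Si](C(C)C)(C(C)C)Oc3c(OC)cc(CCC(=O)OC)cc3-c2c1 | intermediate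
19 | dimethyl 3,3'-(6,6'-dihydroxy-5,5'-dimethoxy[1,1'-biphenyl]-3,3'-diyl)dipropanoate | COC(=O)CCc1cc(OC)c(O)c(-c2cc(CCC(=O)OC)cc(OC)c2O)c1 | intermediate
20 | 3,3'-(6,6'-dihydroxy-5,5'-dimethoxy[1,1'-biphenyl]-3,3'-diyl)dipropanoic acid | COc1cc(CCC(=O)O)cc(-c2cc(CCC(=O)O)cc(OC)c2O)c1O | target

**Step count:** 11 steps in total. The longest linear sequence is 8 steps (steps 1–4, then 8–11). The ring A branch (steps 5–7) joins at step 8.

**Steps most likely to fail**

1. **Step 9 (the labelled step).**
   - Risk: the cycloaddition between the donor-substituted pyrone and the electronically unbiased aryl alkyne may be too slow. Thermal or moisture-induced cleavage of the pyronyl Si–O bond and intermolecular reactions could then overtake it.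
   - Fallback (known chemistry, oxidative phenol coupling): it sets out from methyl dihydroferulate 9 and comes back to the route at biphenol diester 19. Compound 9 is stirred with laccase from Trametes versicolor under O2 in acetate buffer (pH 5)/acetone. The phenoxyl radical has its para position blocked by the side chain, so it should dimerise at the free ortho carbon, and tautomerisation gives 19. The less soluble dimer should precipitate and so escape over-oxidation. Step 11 follows unchanged. This fallback makes no compound outside the list (entry F0).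

2. **Step 8.**
   - Risk: silicon may be substituted twice by the same partner, giving symmetrical silaketals. The labile pyronyl Si–O bond may also hydrolyse during isolation.
   - Fallback (one leaving group on silicon at a time): it sets out from ethynylphenol 13 and comes back at 16. Compound 13 is silylated with chlorodiisopropylsilane (Et3N, CH2Cl2, 0 °C) to the isolable methyl 3-[4-(diisopropylsilyloxy)-3-ethynyl-5-methoxyphenyl]propanoate F1. Its Si–H bond is converted with NBS (CH2Cl2, 0 °C) into the aryloxy(bromo)diisopropylsilane F2. Hydroxypyrone 8, Et3N and DMAP are then added to the same flask to give 16. A symmetrical product cannot form by this route.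

3. **Step 4.**
   - Risk: the electron-rich C3–B bond may undergo protodeboronation during borylation. The lactone may open during oxidation.
   - Fallback (direct C–O coupling, no boron): it sets out from bromide 6 and comes back at 8. Compound 6 is coupled with (E)-benzaldoxime as a hydroxide surrogate (Pd2(dba)3, tBuBrettPhos, Cs2CO3, DMF, 80 °C). The first-formed O-pyronyl benzaldoxime ether F3 should fragment under the same basic conditions to the pyronolate and a nitrile, and acidic work-up gives 8.

**Further compounds**
F0 | step 9 | none | none
F1 | step 8 | methyl 3-[4-(diisopropylsilyloxy)-3-ethynyl-5-methoxyphenyl]propanoate | COC(=O)CCc1cc(OC)c(O[SiH](C(C)C)C(C)C)c(C#C)c1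
F2 | step 8 | methyl 3-{4-[bromo(diisopropyl)silyloxy]-3-ethynyl-5-methoxyphenyl}propanoate | COC(=O)CCc1cc(OC)c(O[Si](Br)(C(C)C)C(C)C)c(C#C)c1
F3 | step 4 | methyl 3-{3-[(E)-benzylideneaminooxy]-4-methoxy-2-oxo-2H-pyran-6-yl}propanoate | COC(=O)CCC1=CC(OC)=C(O/N=C/c2ccccc2)C(=O)O1
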